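**Retrosynthetic overview**
1. Ring C (O1–C2 and C4–C4a) is closed last by acylation and oxa-Michael addition of 3-methylbut-2-enoic acid at the only free arene carbon (C4a). The C5 oxygen is carried as a methyl ether, so only the hydroxyl on C8a (next to the C8 bridge) can become O1; BCl3 then frees 5-OH.
2. Ring A is built de novo by a [3+3] double acylation. Its C3'(CH2 bridge)–C2'(OH)–C1'(CO-iPr) segment is the β-diketone 9, used as bis(silyl enol ether) 11. Its C4'(OH)–C5'(CH3)–C6'(OH) segment is methylmalonyl dichloride 13. The new bonds are C3'–C4' and C1'–C6'.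
3. Diketone 9, which already holds the C8–CH2–C3' bridge, comes from ring-B aldehyde 6 and 5-methylhexane-2,4-dione by boron-mediated aldol condensation at the methyl group, then alkene hydrogenation.
4. Aldehyde 6 comes from 2-methylphloroglucinol by formylation, O-methylation para to the formyl group and benzylation of the two ortho hydroxyls.
5. Ring order: ring B (from 1), ring A (step 8), ring C (step 10).

Key step: step 8

Remark: ring A is numbered C1' (isobutyryl), C2', C3' (CH2 bridge), C4', C5' (CH3), C6'. Enol silyl ethers 10, 11 and 14 are expected as isomer mixtures whose alkene geometry (and the enolisable stereocentres of 14) is lost in step 8, so their SMILES carry no stereodescriptors. Compounds 8, 9 and 15 are drawn as single tautomers.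

**Step 1**
Reactants: 1 2-methylbenzene-1,3,5-triol (2-methylphloroglucinol)
Product: 3 2,4,6-trihydroxy-3-methylbenzaldehyde, via aryl iminium chloride 2 (not isolated)
Conditions: POCl3 (1.1 equiv), DMF (1.5 equiv), EtOAc, 0 → 20 °C; then H2O, 50 °C
Reagents that add atoms: N,N-dimethylformamide CN(C)C=O; water O
Why: Vilsmeier–Haack formylation; the two free ring carbons of 1 are equivalent, and the precipitating iminium salt should resist a second formylation.

**Step 2**
Reactants: 3 2,4,6-trihydroxy-3-methylbenzaldehyde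
Product: 4 2,6-dihydroxy-4-methoxy-3-methylbenzaldehyde
Conditions: MeI (1.05 equiv), NaHCO3 (1.2 equiv), DMF, 35 °C
Reagents that add atoms: iodomethane CI
Why: Williamson O-methylation under a weak base, which should select the 4-OH para to the formyl group because it is the most acidic hydroxyl and is not hydrogen-bonded to the carbonyl.

**Step 3**
Reactants: 4 2,6-dihydroxy-4-methoxy-3-methylbenzaldehyde; 5 benzyl bromide
Product: 6 2,6-bis(benzyloxy)-4-methoxy-3-methylbenzaldehyde
Conditions: 5 (2.5 equiv), K2CO3 (3 equiv), DMF, 60 °C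
Reagents that add atoms: none
Why: Williamson etherification under forcing conditions should alkylate both hydrogen-bonded ortho hydroxyls, and the benzyl ethers tolerate the base, silylation and acylation steps that follow.

**Step 4**
Reactants: 6 2,6-bis(benzyloxy)-4-methoxy-3-methylbenzaldehyde; 7 5-methylhexane-2,4-dione
Product: 8 (1E)-1-[2,6-bis(benzyloxy)-4-methoxy-3-methylphenyl]-6-methylhept-1-ene-3,5-dione
Conditions: 7 (1.5 equiv), B2O3 (0.7 equiv), EtOAc, 75 °C; 6, B(OBu)3 (2 equiv), n-BuNH2 (0.3 equiv), 75 °C; then 0.5 M HCl, 60 °C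
Reagents that add atoms: none
Why: Boron-mediated aldol condensation of the curcuminoid type; the boron chelate blocks Knoevenagel reaction at the central carbon, only the methyl terminus can dehydrate to an enone, and the (E)-alkene is the thermodynamic product.

**Step 5**
Reactants: 8 (1E)-1-[2,6-bis(benzyloxy)-4-methoxy-3-methylphenyl]-6-methylhept-1-ene-3,5-dione
Product: 9 1-[2,6-bis(benzyloxy)-4-methoxy-3-methylphenyl]-6-methylheptane-3,5-dione
Conditions: H2 (1 atm), 10% Pd/C, Ph2S (0.1 equiv), EtOAc, 20 °C
Reagents that add atoms: none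
Why: Catalytic hydrogenation of the conjugated alkene over a sulfide-poisoned palladium catalyst, which should leave the aryl benzyl ethers and the ketones untouched.

**Step 6**
Reactants: 9 1-[2,6-bis(benzyloxy)-4-methoxy-3-methylphenyl]-6-methylheptane-3,5-dione
Product: 11 1-[2,6-bis(benzyloxy)-4-methoxy-3-methylphenyl]-6-methyl-3,5-bis(trimethylsilyloxy)hepta-2,4-diene, via mono(trimethylsilyl) enol ether 10 (not isolated)
Conditions: LiN(iPr)2 (1.05 equiv), THF, −78 → 0 °C; Me3SiCl (1.1 equiv), 20 °C; then −78 °C, LiN(iPr)2 (1.2 equiv), → −45 °C; Me3SiCl (1.3 equiv), → 20 °C; evaporate, pentane, filter under Ar; use crude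
Reagents that add atoms: chlorotrimethylsilane C[Si](C)(C)Cl
Why: Stepwise double enol silylation (1,3-bis(silyl enol ether) synthesis); after O-silylation of the lithium diketonate, the amide base should remove a proton from the arylethyl CH2 (α' in one O-silyl regioisomer, γ in the other, the two interconverting by 1,5-silyl shift) and not from the hindered isopropyl methine, so both converge on one dienolate that is trapped on oxygen.

**Step 7**
Reactants: 12 2-methylpropanedioic acid (methylmalonic acid)
Product: 13 2-methylpropanedioyl dichloride (methylmalonyl dichloride)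
Conditions: SOCl2 (4 equiv), 50 °C; distil under reduced pressure
Reagents that add atoms: thionyl chloride O=S(Cl)Cl
Why: Standard conversion of a malonic acid into its diacid chloride with SOCl2 at a temperature below the onset of decarboxylation.

**Step 8**
Reactants: 11 1-[2,6-bis(benzyloxy)-4-methoxy-3-methylphenyl]-6-methyl-3,5-bis(trimethylsilyloxy)hepta-2,4-diene; 13 2-methylpropanedioyl dichloride
Product: 16 1-[3-[[2,6-bis(benzyloxy)-4-methoxy-3-methylphenyl]methyl]-2,4,6-trihydroxy-5-methylphenyl]-2-methylpropan-1-one, via acyl chloride 14 (not isolated), via pyranone 15 (not isolated)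
Conditions: 13 (1.3 equiv), CH2Cl2, −78 °C, 11 added over 2 h, → 20 °C; evaporate; Mg(OMe)2 (6 equiv), MeOH, reflux, Ar; then 1 M HCl
Reagents that add atoms: none
Why: The diene terminus of 11 (future C3'), its most nucleophilic carbon, attacks one acyl chloride of 13 with loss of Me3SiCl to form C3'–C4' (14); the second acyl chloride then closes a six-membered ring by 6-exo-trig acylation, either at C1' of the remaining silyl enol ether (forming C1'–C6' directly) or at the C2' enol oxygen (pyranone 15). Mg(OMe)2 opens 15 to the magnesium chelate of the methyl 3,5,7-trioxo ester, whose doubly activated C1' attacks the ester carbonyl in a 6-exo-trig Claisen condensation that forms C1'–C6', and enolisation gives aromatic ring A, so both closure modes converge on 16. The closest known reaction types are the uncatalysed terminal C-acylation of 1,3-bis(silyl enol ethers) by acid chlorides, the formation of 4-hydroxy-2-pyranones from silyl enol ethers and malonyl dichlorides, and the Mg(OMe)2-mediated recyclisation of 6-(2-oxoalkyl)-4-hydroxy-2-pyranones to acylphloroglucinols. No stereocentre is formed. The step needs terminal and not central acylation of the diene, which its vinylogous reactivity secures, and it needs Claisen and not aldol ring closure, which magnesium chelation of the triketo ester and the hindrance of the alternative (a tertiary C5' carbanion attacking the isopropyl ketone) secure. Ring B should stay inert because no Lewis acid is used and its oxygens are ether-protected.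

**Step 9**
Reactants: 16 1-[3-[[2,6-bis(benzyloxy)-4-methoxy-3-methylphenyl]methyl]-2,4,6-trihydroxy-5-methylphenyl]-2-methylpropan-1-one
Product: 17 1-[3-[(2,6-dihydroxy-4-methoxy-3-methylphenyl)methyl]-2,4,6-trihydroxy-5-methylphenyl]-2-methylpropan-1-one
Conditions: H2 (1 atm), 10% Pd/C, EtOAc/MeOH, 20 °C
Reagents that add atoms: none
Why: Hydrogenolysis of the two aryl benzyl ethers; the chelated aryl ketone, the methyl ether and the diarylmethane link should be inert under these mild conditions.

**Step 10**
Reactants: 17 1-[3-[(2,6-dihydroxy-4-methoxy-3-methylphenyl)methyl]-2,4,6-trihydroxy-5-methylphenyl]-2-methylpropan-1-one; 18 3-methylbut-2-enoic acid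
Product: 20 7-hydroxy-5-methoxy-2,2,6-trimethyl-8-[[2,4,6-trihydroxy-3-methyl-5-(2-methylpropanoyl)phenyl]methyl]-2,3-dihydro-4H-chromen-4-one, via aryl enone 19 (not isolated)
Conditions: 18 (1.2 equiv), BF3·OEt2 (medium), 60 °C; then NaOAc, MeOH/H2O, 50 °C
Reagents that add atoms: none
Why: Friedel–Crafts acylation at the only unsubstituted arene carbon, then 6-endo-trig oxa-Michael addition; because the other ortho oxygen is a methyl ether, only the hydroxyl next to the bridge carbon can close ring C, which fixes the 6-methyl-8-benzyl pattern.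

**Step 11**
Reactants: 20 7-hydroxy-5-methoxy-2,2,6-trimethyl-8-[[2,4,6-trihydroxy-3-methyl-5-(2-methylpropanoyl)phenyl]methyl]-2,3-dihydro-4H-chromen-4-one
Product: 21 5,7-dihydroxy-2,2,6-trimethyl-8-[[2,4,6-trihydroxy-3-methyl-5-(2-methylpropanoyl)phenyl]methyl]-2,3-dihydro-4H-chromen-4-one
Conditions: BCl3 (6 equiv), CH2Cl2, −78 → 0 °C; then MeOH, H2O
Reagents that add atoms: none
Why: Chelation-assisted cleavage of the aryl methyl ether peri to the C4 carbonyl by BCl3 at low temperature, where the chromanone ring and the diarylmethane should survive.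

**Compound list**
1 | 2-methylbenzene-1,3,5-triol (2-methylphloroglucinol) | Cc1c(O)cc(O)cc1O | starting material
2 | N-[(2,4,6-trihydroxy-3-methylphenyl)methylidene]-N-methylmethanaminium chloride | C[N+](C)=Cc1c(O)cc(O)c(C)c1O.[Cl-] | intermediate (not isolated)
3 | 2,4,6-trihydroxy-3-methylbenzaldehyde | O=Cc1c(O)cc(O)c(C)c1O | intermediate
4 | 2,6-dihydroxy-4-methoxy-3-methylbenzaldehyde | O=Cc1c(O)cc(OC)c(C)c1O | intermediate
5 | benzyl bromide | BrCc1ccccc1 | starting material
6 | 2,6-bis(benzyloxy)-4-methoxy-3-methylbenzaldehyde | O=Cc1c(OCc2ccccc2)cc(OC)c(C)c1OCc1ccccc1 | intermediate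
7 | 5-methylhexane-2,4-dione | CC(C)C(=O)CC(C)=O | starting material
8 | (1E)-1-[2,6-bis(benzyloxy)-4-methoxy-3-methylphenyl]-6-methylhept-1-ene-3,5-dione | CC(C)C(=O)CC(=O)/C=C/c1c(OCc2ccccc2)cc(OC)c(C)c1OCc1ccccc1 | intermediate
9 | 1-[2,6-bis(benzyloxy)-4-methoxy-3-methylphenyl]-6-methylheptane-3,5-dione | CC(C)C(=O)CC(=O)CCc1c(OCc2ccccc2)cc(OC)c(C)c1OCc1ccccc1 | intermediate
10 | 1-[2,6-bis(benzyloxy)-4-methoxy-3-methylphenyl]-6-methyl-3-(trimethylsilyloxy)hept-3-en-5-one (in admixture with its 5-silyloxy regioisomer) | CC(C)C(=O)C=C(CCc1c(OCc2ccccc2)cc(OC)c(C)c1OCc1ccccc1)O[Si](C)(C)C | intermediate (not isolated)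
11 | 1-[2,6-bis(benzyloxy)-4-methoxy-3-methylphenyl]-6-methyl-3,5-bis(trimethylsilyloxy)hepta-2,4-diene | CC(C)C(O[Si](C)(C)C)=CC(O[Si](C)(C)C)=CCc1c(OCc2ccccc2)cc(OC)c(C)c1OCc1ccccc1 | intermediate
12 | 2-methylpropanedioic acid (methylmalonic acid) | CC(C(=O)O)C(=O)O | starting material
13 | 2-methylpropanedioyl dichloride (methylmalonyl dichloride) | CC(C(Cl)=O)C(Cl)=O | intermediate
14 | 4-[[2,6-bis(benzyloxy)-4-methoxy-3-methylphenyl]methyl]-2,8-dimethyl-3,5-dioxo-7-(trimethylsilyloxy)non-6-enoyl chloride | CC(C)C(O[Si](C)(C)C)=CC(=O)C(Cc1c(OCc2ccccc2)cc(OC)c(C)c1OCc1ccccc1)C(=O)C(C)C(Cl)=O | intermediate (not isolated)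
15 | 5-[[2,6-bis(benzyloxy)-4-methoxy-3-methylphenyl]methyl]-4-hydroxy-3-methyl-6-(3-methyl-2-oxobutyl)-2H-pyran-2-one | CC(C)C(=O)CC1=C(Cc2c(OCc3ccccc3)cc(OC)c(C)c2OCc2ccccc2)C(O)=C(C)C(=O)O1 | intermediate (not isolated)
16 | 1-[3-[[2,6-bis(benzyloxy)-4-methoxy-3-methylphenyl]methyl]-2,4,6-trihydroxy-5-methylphenyl]-2-methylpropan-1-one | Cc1c(O)c(Cc2c(OCc3ccccc3)cc(OC)c(C)c2OCc2ccccc2)c(O)c(C(=O)C(C)C)c1O | intermediate
17 | 1-[3-[(2,6-dihydroxy-4-methoxy-3-methylphenyl)methyl]-2,4,6-trihydroxy-5-methylphenyl]-2-methylpropan-1-one | Cc1c(O)c(Cc2c(O)cc(OC)c(C)c2O)c(O)c(C(=O)C(C)C)c1O | intermediate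
18 | 3-methylbut-2-enoic acid | CC(C)=CC(=O)O | starting material
19 | 1-[2,4-dihydroxy-6-methoxy-5-methyl-3-[[2,4,6-trihydroxy-3-methyl-5-(2-methylpropanoyl)phenyl]methyl]phenyl]-3-methylbut-2-en-1-one | Cc1c(O)c(Cc2c(O)c(C)c(OC)c(C(=O)C=C(C)C)c2O)c(O)c(C(=O)C(C)C)c1O | intermediate (not isolated)
20 | 7-hydroxy-5-methoxy-2,2,6-trimethyl-8-[[2,4,6-trihydroxy-3-methyl-5-(2-methylpropanoyl)phenyl]methyl]-2,3-dihydro-4H-chromen-4-one | Cc1c(O)c(Cc2c(O)c(C)c(OC)c3c2OC(C)(C)CC3=O)c(O)c(C(=O)C(C)C)c1O | intermediate
21 | 5,7-dihydroxy-2,2,6-trimethyl-8-[[2,4,6-trihydroxy-3-methyl-5-(2-methylpropanoyl)phenyl]methyl]-2,3-dihydro-4H-chromen-4-one | Cc1c(O)c(Cc2c(O)c(C)c(O)c3c2OC(C)(C)CC3=O)c(O)c(C(=O)C(C)C)c1O | target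

**Step count**
Total: 11 steps. Longest linear sequence: 10 steps (steps 1–6 and 8–11); step 7 is a one-step branch.

**Steps most likely to fail**

1. Step 8. The bifunctional acid chloride may acylate two diene molecules or lose HCl to a ketene before ring closure, and in the Mg(OMe)2 stage ring closure may take the aldol course or stall. Fallback, from 11 back to 16: 11 is acylated without catalyst (CH2Cl2, −78 → 20 °C) by the monofunctional methyl 3-chloro-2-methyl-3-oxopropanoate F1, which cannot bridge two dienes. F1 is made from 3-methoxy-2-methyl-3-oxopropanoic acid (assumed purchasable) and oxalyl chloride. Aqueous work-up gives the open-chain methyl 4-[[2,6-bis(benzyloxy)-4-methoxy-3-methylphenyl]methyl]-2,8-dimethyl-3,5,7-trioxononanoate F2. F2 is purified and cyclised in a separate Claisen condensation with Mg(OMe)2 in MeOH to give 16.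

2. Step 6. Deprotonation at the isopropyl methine or silylation on carbon would give regioisomeric silyl species that do not carry the nucleophilic C3' terminus. Fallback, from 6 and 1 back to 16: ring A is taken from a preformed acylphloroglucinol instead of being built. Reduction of 6 with NaBH4 in MeOH gives [2,6-bis(benzyloxy)-4-methoxy-3-methylphenyl]methanol F3. Friedel–Crafts acylation of 1 with 2-methylpropanoyl chloride and AlCl3 gives 2-methyl-1-(2,4,6-trihydroxy-3-methylphenyl)propan-1-one F4. Acid-catalysed Friedel–Crafts benzylation (TsOH, dioxane, 20 °C) of F4, used in excess, at its single free ring carbon with F3 gives 16.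

3. Step 10. The hot Lewis acid may fragment the electron-rich diarylmethane bridge, or the phenols may be esterified without C-acylation. Fallback, from 17 back to 20: Hoesch reaction of 17 with MeCN, ZnCl2 and HCl in Et2O at 0 °C gives the aryl ketiminium chloride F5. Warm water hydrolyses F5 to the methyl ketone 1-[3-[(3-acetyl-2,6-dihydroxy-4-methoxy-5-methylphenyl)methyl]-2,4,6-trihydroxy-5-methylphenyl]-2-methylpropan-1-one F6. Kabbe condensation of F6 with acetone and pyrrolidine (MeOH, 50 °C) closes ring C onto the only hydroxyl ortho to the acetyl group and gives 20.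

**Further compounds**
F1 | step 8 | methyl 3-chloro-2-methyl-3-oxopropanoate | COC(=O)C(C)C(Cl)=O
F2 | step 8 | methyl 4-[[2,6-bis(benzyloxy)-4-methoxy-3-methylphenyl]methyl]-2,8-dimethyl-3,5,7-trioxononanoate | COC(=O)C(C)C(=O)C(Cc1c(OCc2ccccc2)cc(OC)c(C)c1OCc1ccccc1)C(=O)CC(=O)C(C)C
F3 | step 6 | [2,6-bis(benzyloxy)-4-methoxy-3-methylphenyl]methanol | OCc1c(OCc2ccccc2)cc(OC)c(C)c1OCc1ccccc1
F4 | step 6 | 2-methyl-1-(2,4,6-trihydroxy-3-methylphenyl)propan-1-one | Cc1c(O)cc(O)c(C(=O)C(C)C)c1O
F5 | step 10 | 1-[2,4-dihydroxy-6-methoxy-5-methyl-3-[[2,4,6-trihydroxy-3-methyl-5-(2-methylpropanoyl)phenyl]methyl]phenyl]ethan-1-iminium chloride | CC(=[NH2+])c1c(OC)c(C)c(O)c(Cc2c(O)c(C)c(O)c(C(=O)C(C)C)c2O)c1O.[Cl-]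
F6 | step 10 | 1-[3-[(3-acetyl-2,6-dihydroxy-4-methoxy-5-methylphenyl)methyl]-2,4,6-trihydroxy-5-methylphenyl]-2-methylpropan-1-one | CC(=O)c1c(OC)c(C)c(O)c(Cc2c(O)c(C)c(O)c(C(=O)C(C)C)c2O)c1O
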